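Ring B (C5–C10) is grown from a cyclopentanone. A catalytic asymmetric Diels–Alder reaction builds ring A on a 2-carbomethoxy-3-methylcyclopentenone and places the future C9 carbon on quaternary C10, cis to the C5 methyl group. In the key step the derived 2-formylcyclopentanone undergoes reductive C8–C9 pinacol closure to a cyclopropane-1,2-diol, and acid-induced cleavage of its C8–C10 bond with retention at C10 inserts C9 into the ring. One operation thus forms ring B, its C8 ketone/C9 carbinol (the α-ketol of the target) and the trans ring fusion (C10–H anti to C5–CH3). Ring A is then reduced to the equatorial C3 alcohol and acylated with the trienoic acid.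

Key step: step 8

Remarks on the chemistry:
- Atom numbers C1–C15 are those of the eremophilane skeleton of the target: ring A = C1–C5, C10; ring B = C5–C10; C11–C13 = isopropylidene on C7; C14 on C5; C15 on C4. β is the face of the C5 methyl group.
- The (S,S) ligand in step 4 is assumed to deliver the diene to the face of 3 that leads to 6; if the sense is opposite, the (R,R) ligand is used.
- C8 in 10, 14, 15, 16 and 17 is an inconsequential epimer mixture (the centre becomes a ketone again) and is left unspecified in the SMILES.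
- C4 of 6–14 is drawn α (the expected endo adduct); either epimer converges in step 10.

Step 1
Reactants: 1 3-methylcyclopent-2-en-1-one
Product: 2 2-iodo-3-methylcyclopent-2-en-1-one
Conditions: I2, K2CO3, DMAP (cat.), THF/H2O, rt
Reagents that add atoms: iodine II
Why: Baylis–Hillman-type α-iodination (conjugate addition of DMAP, iodination of the enolate, elimination) should give the 2-iodoenone, since C2 is the only vinylic C–H.

Step 2
Reactants: 2 2-iodo-3-methylcyclopent-2-en-1-one
Product: 3 methyl 2-methyl-5-oxocyclopent-1-ene-1-carboxylate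
Conditions: PdCl2(PPh3)2 (cat.), CO (1 atm), MeOH, Et3N, DMF, 60 °C
Reagents that add atoms: carbon monoxide [C-]#[O+]; methanol CO
Why: Heck-type alkoxycarbonylation (oxidative addition of zerovalent palladium to the vinyl iodide, CO insertion, methanolysis) should convert the α-iodoenone into the doubly activated dienophile.

Step 3
Reactants: 4 pent-1-en-3-one
Product: 5 (Z)-triisopropyl(penta-1,3-dien-3-yloxy)silane
Conditions: iPr3SiOTf, Et3N, CH2Cl2, 0 °C
Reagents that add atoms: triisopropylsilyl triflate CC(C)[Si](C(C)C)(C(C)C)OS(=O)(=O)C(F)(F)F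
Why: Soft enolisation and O-silylation of the ethyl ketone (silyl enol ether formation) should give mainly the Z enol ether, in which the C4 methyl points outward in the s-cis diene.

Step 4
Reactants: 3 methyl 2-methyl-5-oxocyclopent-1-ene-1-carboxylate; 5 (Z)-triisopropyl(penta-1,3-dien-3-yloxy)silane
Product: 6 cis-hydrindanone adduct (ring A fused at C5–C10 to the cyclopentanone C5–C6–C7–C8(=O)–C10; C2=C3 silyl enol ether; C5 methyl and C10 CO2Me both β; C4 methyl α)
Conditions: [Cu((S,S)-tBu-box)](SbF6)2 (10 mol %), 4 Å MS, CH2Cl2, −40 °C to rt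
Reagents that add atoms: none
Why: Lewis-acid-catalysed Diels–Alder reaction in which the β-keto ester chelates divalent copper; the nucleophilic diene terminus C4 bonds to the β-carbon C5 (para rule of 2-siloxydienes), suprafacial addition to the ring dienophile makes the C5 methyl and the C10 ester cis, the box ligand selects the face (absolute configuration of C5 and C10), and endo approach of the ring ketone should place the C4 methyl α.

Step 5
Reactants: 6 cis-hydrindanone adduct
Product: 9 C7-isopropylidene keto ester, via aldol adduct 7 (not isolated), via tertiary mesylate 8 (not isolated)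
Conditions: LiN(iPr)2, THF, −78 °C; acetone; MsCl, −78 to 0 °C; DBU, rt
Reagents that add atoms: acetone CC(C)=O
Why: Only C7 of 6 can be enolised (C10 is quaternary), so directed aldol addition to acetone and E1cB elimination of the mesylate (aldol condensation) should give the conjugated tetrasubstituted enone, without a stereocentre at C7.

Step 6
Reactants: 9 C7-isopropylidene keto ester
Product: 10 allylic 1,3-diol (C8–OH and C10–CH2OH; C8 epimers)
Conditions: iBu2AlH (5 equiv), CH2Cl2, −78 to 0 °C; Rochelle salt
Reagents that add atoms: none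
Why: Hydride reduction of the ester to the primary alcohol and 1,2-reduction of the enone carbonyl leave the silyl enol ether untouched; the new C8 centre is removed again in step 7.

Step 7
Reactants: 10 allylic 1,3-diol
Product: 11 β-keto aldehyde (C10–CHO β, C8 enone)
Conditions: Dess–Martin periodinane, NaHCO3, CH2Cl2, 0 °C to rt
Reagents that add atoms: none
Why: Dess–Martin oxidation of both alcohols under buffered, non-nucleophilic conditions should spare the silyl enol ether and avoid deformylation of the non-enolisable 2-formyl ketone.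

Step 8
Reactants: 11 β-keto aldehyde
Product: 13 9α-hydroxy-8-oxo trans-decalin (10α-H; C2=C3 silyl enol ether; C7 isopropylidene; 4α-methyl), via cyclopropanediol 12 (not isolated)
Conditions: SmI2 (2.2 equiv), THF, −78 °C; then AcOH, THF/H2O, 0 °C to rt
Reagents that add atoms: none
Why: SmI2 reduces the C9 aldehyde and the C8 carbonyl to ketyls that couple across C8–C9 to the samarium-chelated cis-cyclopropane-1,2-diolate 12, and on acidification the cyclopropanol opens electrophilically at the C8–C10 bond, C10 being protonated and C8 becoming the ketone, so the cyclopentanone is enlarged by the inserted C9 to six-membered ring B. The closest known reaction type is the reductive rearrangement of 2-acyl cycloalkanones and other 2,2-disubstituted 1,3-dicarbonyl compounds to α-ketols through cyclopropane-1,2-diols (Clemmensen-type reduction, or SmI2 pinacol cyclisation of 1,3-diketones followed by acid-induced cyclopropanol cleavage). The only ring closure is the 3-exo pinacol coupling that forms the three-membered ring; ring B arises by cleavage of the bond shared by the three- and five-membered rings. C10 is set by retention of configuration in the front-side protonolysis of the C8–C10 bond, so hydrogen takes the α position vacated by C8 while C9 stays cis to the C5 methyl (trans ring fusion), the stereochemical information coming from the Diels–Alder step. C9 is set by the cis-diolate (hydroxyl anti to the five-membered ring), which becomes the equatorial 9α-hydroxyl and is also the thermodynamic epimer of the α-ketol. The step needs cleavage of C8–C10 rather than C9–C10 or C8–C9, which the tertiary allylic carbinol C8 (better donor, conjugated ketone formed) and the relief of bicyclo[3.1.0]hexane strain should secure, and it needs the silyl enol ether to survive, which SmI2 and dilute acetic acid should allow.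

Step 9
Reactants: 13 9α-hydroxy-8-oxo trans-decalin
Product: 14 8,9α-diol (allylic C8–OH; C8 epimers)
Conditions: NaBH4, CeCl3·7H2O, MeOH/THF, −78 to −40 °C
Reagents that add atoms: none
Why: Luche 1,2-reduction masks the C8 carbonyl as an allylic alcohol so that the enone and α-ketol are not destroyed by the dissolving metal in step 11; the C8 configuration is immaterial.

Step 10
Reactants: 14 8,9α-diol
Product: 16 8,9α-dihydroxy-3-ketone with 4β-methyl, via 4-epi ketone 15 (not isolated)
Conditions: Bu4NF, THF, 0 °C; then NaOMe (cat.), MeOH, rt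
Reagents that add atoms: none
Why: Fluoride cleaves the silyl enol ether, and methoxide then equilibrates C4 through the C3 enolate towards the equatorial 4β-methyl (cis to the C5 methyl), because the axial 4α-methyl of the rigid trans-decalin suffers two 1,3-diaxial interactions; the minor epimer can be resubmitted.

Step 11
Reactants: 16 8,9α-dihydroxy-3-ketone
Product: 17 3α,8,9α-triol
Conditions: Li, NH3(l), THF, tBuOH, −78 to −33 °C; NH4Cl
Reagents that add atoms: none
Why: Dissolving-metal reduction of the ketone is thermodynamically controlled and should give the equatorial 3α-alcohol, whereas hydride reagents would attack anti to the axial C5 methyl and give the axial epimer; the isolated tetrasubstituted alkene and the alkoxides are inert.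

Step 12
Reactants: 17 3α,8,9α-triol
Product: 18 3α,9α-dihydroxy-8-ketone (C7 isopropylidene, 10α-H)
Conditions: MnO2 (activated, excess), CH2Cl2, rt
Reagents that add atoms: none
Why: MnO2 oxidises only the allylic C8 alcohol, restoring the conjugated ketone and leaving the saturated C3 and C9 alcohols.

Step 13
Reactants: 19 (E)-non-3-en-2-one; 20 triethyl (E)-4-phosphonocrotonate
Product: 21 ethyl (2E,4E,6E)-5-methyldodeca-2,4,6-trienoate
Conditions: LiN(SiMe3)2, THF, −78 °C to rt
Reagents that add atoms: none
Why: Vinylogous Horner–Wadsworth–Emmons olefination of the methyl ketone should give mainly the 4E trisubstituted alkene (the larger alkenyl group trans to the dienoate chain); the minor 4Z isomer is removed by chromatography.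

Step 14
Reactants: 21 ethyl (2E,4E,6E)-5-methyldodeca-2,4,6-trienoate
Product: 22 (2E,4E,6E)-5-methyldodeca-2,4,6-trienoic acid
Conditions: LiOH, THF/MeOH/H2O, rt; then dilute HCl
Reagents that add atoms: water (as hydroxide) O
Why: Saponification of the ethyl ester; the conjugated all-E triene is stable to aqueous hydroxide at room temperature.

Step 15
Reactants: 22 (2E,4E,6E)-5-methyldodeca-2,4,6-trienoic acid; 18 3α,9α-dihydroxy-8-ketone
Product: 24 target ester, via mixed anhydride 23 (not isolated)
Conditions: 2,4,6-trichlorobenzoyl chloride, Et3N, THF, rt; then 18 (1.0 equiv), DMAP, toluene, 0 °C to rt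
Reagents that add atoms: none
Why: Yamaguchi esterification should acylate the equatorial C3 hydroxyl in preference to the C9 hydroxyl, which is hydrogen-bonded to the C8 carbonyl, inductively deactivated and flanked by C10 and the ketone; no stereocentre is touched.

Compound list
1 | 3-methylcyclopent-2-en-1-one | CC1=CC(=O)CC1 | starting material
2 | 2-iodo-3-methylcyclopent-2-en-1-one | CC1=C(I)C(=O)CC1 | intermediate
3 | methyl 2-methyl-5-oxocyclopent-1-ene-1-carboxylate | COC(=O)C1=C(C)CCC1=O | intermediate
4 | pent-1-en-3-one | C=CC(=O)CC | starting material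
5 | (Z)-triisopropyl(penta-1,3-dien-3-yloxy)silane | C=C/C(O[Si](C(C)C)(C(C)C)C(C)C)=C/C | intermediate
6 | methyl 3a,4-dimethyl-1-oxo-5-(triisopropylsilyloxy)-2,3,3a,4,7,7a-hexahydro-1H-indene-7a-carboxylate, cis-fused (C5 methyl and C10 ester β, C4 methyl α) | COC(=O)[C@]12CC=C(O[Si](C(C)C)(C(C)C)C(C)C)[C@@H](C)[C@@]1(C)CCC2=O | intermediate
7 | aldol adduct of 6 with acetone at C7 (2-hydroxypropan-2-yl; C7 epimers) | COC(=O)[C@]12CC=C(O[Si](C(C)C)(C(C)C)C(C)C)[C@@H](C)[C@@]1(C)CC(C(C)(C)O)C2=O | intermediate
8 | methanesulfonate of the tertiary alcohol of 7 | COC(=O)[C@]12CC=C(O[Si](C(C)C)(C(C)C)C(C)C)[C@@H](C)[C@@]1(C)CC(C(C)(C)OS(C)(=O)=O)C2=O | intermediate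
9 | methyl 3a,4-dimethyl-1-oxo-2-(propan-2-ylidene)-5-(triisopropylsilyloxy)-2,3,3a,4,7,7a-hexahydro-1H-indene-7a-carboxylate (configuration as 6) | COC(=O)[C@]12CC=C(O[Si](C(C)C)(C(C)C)C(C)C)[C@@H](C)[C@@]1(C)CC(=C(C)C)C2=O | intermediate
10 | diol from 9: C10 hydroxymethyl (β) and C8 allylic alcohol (C8 epimers), otherwise as 9 | OC[C@]12CC=C(O[Si](C(C)C)(C(C)C)C(C)C)[C@@H](C)[C@@]1(C)CC(=C(C)C)C2O | intermediate
11 | 3a,4-dimethyl-1-oxo-2-(propan-2-ylidene)-5-(triisopropylsilyloxy)-2,3,3a,4,7,7a-hexahydro-1H-indene-7a-carbaldehyde (C10 formyl β, cis to the C5 methyl) | O=C[C@]12CC=C(O[Si](C(C)C)(C(C)C)C(C)C)[C@@H](C)[C@@]1(C)CC(=C(C)C)C2=O | intermediate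
12 | cis-cyclopropane-1,2-diol: C8(OH)–C9H(OH) bond closed, cyclopropane C8–C9–C10 fused to ring A and to the cyclopentane, both hydroxyls anti to the five-membered ring | O[C@H]1[C@]23CC=C(O[Si](C(C)C)(C(C)C)C(C)C)[C@@H](C)[C@@]2(C)CC(=C(C)C)[C@]13O | intermediate
13 | 9α-hydroxy-4α,5β-dimethyl-7-(propan-2-ylidene)-3-(triisopropylsilyloxy)-10αH-decal-2-en-8-one (trans-fused) | CC(C)[Si](C(C)C)(C(C)C)OC1=CC[C@H]2[C@H](O)C(=O)C(=C(C)C)C[C@]2(C)[C@@H]1C | intermediate
14 | 8,9α-diol from 13 (C8 epimers), silyl enol ether retained | CC(C)[Si](C(C)C)(C(C)C)OC1=CC[C@H]2[C@H](O)C(O)C(=C(C)C)C[C@]2(C)[C@@H]1C | intermediate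
15 | 8,9α-dihydroxy-4α,5β-dimethyl-7-(propan-2-ylidene)-trans-decalin-3-one (4-epi ketone) | O=C1CC[C@H]2[C@H](O)C(O)C(=C(C)C)C[C@]2(C)[C@@H]1C | intermediate
16 | 8,9α-dihydroxy-4β,5β-dimethyl-7-(propan-2-ylidene)-trans-decalin-3-one (10α-H) | O=C1CC[C@H]2[C@H](O)C(O)C(=C(C)C)C[C@]2(C)[C@H]1C | intermediate
17 | 4β,5β-dimethyl-7-(propan-2-ylidene)-trans-decalin-3α,8,9α-triol (10α-H; C8 epimers) | O[C@@H]1CC[C@H]2[C@H](O)C(O)C(=C(C)C)C[C@]2(C)[C@H]1C | intermediate
18 | 3α,9α-dihydroxy-10αH-eremophil-7(11)-en-8-one (4β,5β-dimethyl, trans-fused) | O[C@@H]1CC[C@H]2[C@H](O)C(=O)C(=C(C)C)C[C@]2(C)[C@H]1C | intermediate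
19 | (E)-non-3-en-2-one | CCCCC/C=C/C(C)=O | starting material
20 | triethyl (E)-4-phosphonocrotonate | CCOC(=O)/C=C/CP(=O)(OCC)OCC | starting material
21 | ethyl (2E,4E,6E)-5-methyldodeca-2,4,6-trienoate | CCCCC/C=C/C(C)=C/C=C/C(=O)OCC | intermediate
22 | (2E,4E,6E)-5-methyldodeca-2,4,6-trienoic acid | CCCCC/C=C/C(C)=C/C=C/C(=O)O | intermediate
23 | mixed anhydride of 22 with 2,4,6-trichlorobenzoic acid | CCCCC/C=C/C(C)=C/C=C/C(=O)OC(=O)c1c(Cl)cc(Cl)cc1Cl | intermediate
24 | 9α-hydroxy-8-oxo-10αH-eremophil-7(11)-en-3α-yl (2E,4E,6E)-5-methyldodeca-2,4,6-trienoate (4β,5β-dimethyl, trans-fused) | CCCCC/C=C/C(C)=C/C=C/C(=O)O[C@@H]1CC[C@H]2[C@H](O)C(=O)C(=C(C)C)C[C@]2(C)[C@H]1C | target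

Total step count: 15. Longest linear sequence: 12 steps (steps 1, 2, 4–12, 15).

Steps most likely to fail

Step 8. The cyclopropanediol may open in the wrong sense (cleavage of C9–C10, or a base-type opening with inversion at C10 that would give the cis ring fusion), the aldehyde may be reduced without C–C coupling, or acid may trigger a semipinacol opening of the vinylcyclopropanol. The fallback sets out from diol 10 and comes back at 13. MnO2 oxidises only the allylic C8 alcohol to the hydroxymethyl enone F1. I2, PPh3 and imidazole in hot toluene then give the neopentyl iodomethyl enone F2. A Dowd–Beckwith radical ring expansion (Bu3SnH, AIBN, slow addition, benzene, reflux) should give the ring-expanded 9-deoxy enone F3, the C10 radical taking hydrogen anti to the axial C5 methyl. Kinetic enolisation towards C9 (LiN(SiMe3)2, −78 °C) and oxidation with 2-(phenylsulfonyl)-3-phenyloxaziridine from the α face then gives 13.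

Step 4. The tetrasubstituted dienophile may react too slowly when two adjacent quaternary centres are formed, the catalyst may give poor facial selectivity, or Mukaiyama–Michael addition may stop before ring closure. The fallback sets out from 2 and comes back at 10, replacing catalyst control by a covalently bound auxiliary that is lost in a reduction the route contains anyway. Carbonylation of 2 in the presence of the appropriate enantiomer of 8-phenylmenthol (PdCl2(PPh3)2, CO, Et3N) gives the 8-phenylmenthyl dienophile F4. Et2AlCl-promoted Diels–Alder reaction with 5 at −78 °C, the aryl group shielding one face, gives the auxiliary adduct F5. The sequence of step 5 then gives the auxiliary aldol F6, the auxiliary mesylate F7 and the auxiliary isopropylidene ester F8. Reduction with iBu2AlH as in step 6 releases the auxiliary and gives 10.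

Step 15. The C9 hydroxyl may be acylated as well, or in place of the C3 hydroxyl. The fallback sets out from triol 17 and comes back at 24. PhB(OH)2 in toluene with azeotropic removal of water ties up the vicinal 8,9-diol as the cyclic phenylboronate F9, leaving only the C3 hydroxyl free. Acylation with 22 (EDC, DMAP, CH2Cl2) gives the boronate ester F10. Exchange with pinacol releases the 3-O-acyl 8,9-diol F11, and MnO2 oxidation of its allylic C8 alcohol gives 24.

Further compounds
F1 | step 8 | hydroxymethyl enone (C10–CH2OH, C8 ketone, otherwise as 11) | OC[C@]12CC=C(O[Si](C(C)C)(C(C)C)C(C)C)[C@@H](C)[C@@]1(C)CC(=C(C)C)C2=O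
F2 | step 8 | iodomethyl enone (C10–CH2I) | IC[C@]12CC=C(O[Si](C(C)C)(C(C)C)C(C)C)[C@@H](C)[C@@]1(C)CC(=C(C)C)C2=O
F3 | step 8 | 9-deoxy analogue of 13 (trans-decalin-8-one, 10α-H) | CC(C)[Si](C(C)C)(C(C)C)OC1=CC[C@H]2CC(=O)C(=C(C)C)C[C@]2(C)[C@@H]1C
F4 | step 4 | 8-phenylmenthyl 2-methyl-5-oxocyclopent-1-ene-1-carboxylate (hand of the auxiliary not drawn in F4–F8) | CC1CCC(C(C1)OC(=O)C1=C(C)CCC1=O)C(C)(C)c1ccccc1
F5 | step 4 | 8-phenylmenthyl ester analogue of 6 | CC1CCC(C(C1)OC(=O)[C@]12CC=C(O[Si](C(C)C)(C(C)C)C(C)C)[C@@H](C)[C@@]1(C)CCC2=O)C(C)(C)c1ccccc1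
F6 | step 4 | 8-phenylmenthyl ester analogue of 7 | CC1CCC(C(C1)OC(=O)[C@]12CC=C(O[Si](C(C)C)(C(C)C)C(C)C)[C@@H](C)[C@@]1(C)CC(C(C)(C)O)C2=O)C(C)(C)c1ccccc1
F7 | step 4 | 8-phenylmenthyl ester analogue of 8 | CC1CCC(C(C1)OC(=O)[C@]12CC=C(O[Si](C(C)C)(C(C)C)C(C)C)[C@@H](C)[C@@]1(C)CC(C(C)(C)OS(C)(=O)=O)C2=O)C(C)(C)c1ccccc1
F8 | step 4 | 8-phenylmenthyl ester analogue of 9 | CC1CCC(C(C1)OC(=O)[C@]12CC=C(O[Si](C(C)C)(C(C)C)C(C)C)[C@@H](C)[C@@]1(C)CC(=C(C)C)C2=O)C(C)(C)c1ccccc1
F9 | step 15 | cyclic 8,9-phenylboronate of 17 | O[C@@H]1CC[C@H]2[C@@H]3OB(c4ccccc4)OC3C(=C(C)C)C[C@]2(C)[C@H]1C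
F10 | step 15 | 3-O-trienoyl ester of F9 | CCCCC/C=C/C(C)=C/C=C/C(=O)O[C@@H]1CC[C@H]2[C@@H]3OB(c4ccccc4)OC3C(=C(C)C)C[C@]2(C)[C@H]1C
F11 | step 15 | 3-O-trienoyl 8,9α-diol | CCCCC/C=C/C(C)=C/C=C/C(=O)O[C@@H]1CC[C@H]2[C@H](O)C(O)C(=C(C)C)C[C@]2(C)[C@H]1C
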